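The depside ester bond is cut last, leaving a fully substituted ring A phenol and a chlorinated ring B acid from atraric acid. Ring A (C1 CO2Me, C2 CH3, C3 CH3, C4 O, C5 CH3, C6 OCH3) is finished through its adjacent C1 carboxyl and C2 methyl: a C1–C2 aryne, polarised by the neighbouring C6 methoxy, takes methyl at C2 from methyllithium and carbon dioxide at C1, forming both C–C bonds in one flask. The aryne precursor is a pentasubstituted chlorobenzene with C3 methyl, C4 OMOM, C5 methyl, C6 methoxy, chlorine at C2 and the single ring hydrogen at C1, made from 3-chloro-5-methoxyphenol by two directed lithiation–methylation rounds.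

Key step: step 4

Remark: atraric acid carries hydrogen where ring B of the target carries chlorine, so the chlorine is introduced by chlorinating atraric acid at its only free ring position (step 7); ring A labels C1 to C6 follow the paragraph above, whereas systematic names use their own locants.

Step 1
Reactants: 1 3-chloro-5-methoxyphenol
Product: 2 1-chloro-3-methoxy-5-(methoxymethoxy)benzene
Conditions: MOMCl, iPr2NEt, CH2Cl2, 0 °C to rt
Reagents that add atoms: chloromethyl methyl ether (MOMCl), COCCl
Why: O-alkylation of the phenol with an alpha-chloro ether and an amine base (MOM protection) should be clean and installs the acetal oxygen that directs both later lithiations.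

Step 2
Reactants: 2 1-chloro-3-methoxy-5-(methoxymethoxy)benzene
Product: 4 5-chloro-1-methoxy-3-(methoxymethoxy)-2-methylbenzene, via aryllithium 3 (not isolated)
Conditions: n-BuLi, THF, −78 to −40 °C; MeI, −78 °C to rt
Reagents that add atoms: iodomethane, CI
Why: Directed ortho-metalation should occur at the hydrogen flanked by the two oxygen donors (cooperative coordination by OMOM and OMe), giving an aryllithium that is para to chlorine and so cannot lose LiCl, and this is methylated by iodomethane.

Step 3
Reactants: 4 5-chloro-1-methoxy-3-(methoxymethoxy)-2-methylbenzene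
Product: 6 1-chloro-5-methoxy-3-(methoxymethoxy)-2,4-dimethylbenzene, via aryllithium 5 (not isolated)
Conditions: s-BuLi, THF, −78 °C; MeI, −78 °C to rt
Reagents that add atoms: iodomethane, CI
Why: In this second directed ortho-metalation both remaining hydrogens are ortho to chlorine, so the better chelating and more acidifying OMOM group should steer lithiation to its own side, and at −78 °C the ortho-chloroaryllithium should persist long enough to be methylated.

Step 4
Reactants: 6 1-chloro-5-methoxy-3-(methoxymethoxy)-2,4-dimethylbenzene; 7 methyllithium; 8 carbon dioxide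
Product: 12 2-methoxy-4-(methoxymethoxy)-3,5,6-trimethylbenzoic acid, via chloroaryllithium 9 (not isolated), via aryne 10 (not isolated), via trimethylaryllithium 11 (not isolated)
Conditions: s-BuLi (1.05 equiv), THF, −78 °C; MeLi (4 equiv), −78 to −10 °C; cannulation onto excess solid CO2 in THF, −78 °C; cold 1 M HCl to pH 3
Reagents that add atoms: none
Why: sec-Butyllithium should remove the one remaining ring hydrogen, acidified by the flanking chlorine and methoxy, to give 9; on warming 9 loses LiCl to aryne 10, methyllithium adds to the aryne carbon remote from the methoxy-bearing carbon (C2) to give 11, and 11 is carboxylated at C1. The closest known reaction type is the generation of 3-alkoxyarynes from 3-haloanisoles with alkyllithiums, followed by regioselective carbolithiation and electrophilic quench of the resulting 2-alkoxyaryllithium. No ring is closed and no stereocentre is formed. The step needs the C–CH3 bond to form at C2 and not at C1: the inductively withdrawing C6 methoxy stabilises carbanion character at C1 and distorts the aryne toward attack at the distal carbon, the donating C3 methyl disfavours the alternative carbanion at C2, and together these should outweigh the small steric cost of the C3 methyl. Methyl transfer over other aryne-consuming pathways is secured by consuming the sec-butyllithium at −78 °C, where 9 is persistent, and by having a large excess of the small methyllithium present during warming. The inverse quench onto excess CO2 should keep methyllithium from adding to the hindered lithium carboxylate.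

Step 5
Reactants: 12 2-methoxy-4-(methoxymethoxy)-3,5,6-trimethylbenzoic acid
Product: 13 methyl 2-methoxy-4-(methoxymethoxy)-3,5,6-trimethylbenzoate
Conditions: MeI, K2CO3, DMF, rt
Reagents that add atoms: iodomethane, CI
Why: Carboxylate O-alkylation (SN2 at iodomethane) avoids a tetrahedral intermediate at the di-ortho-substituted carbonyl and leaves the MOM ether untouched.

Step 6
Reactants: 13 methyl 2-methoxy-4-(methoxymethoxy)-3,5,6-trimethylbenzoate
Product: 14 methyl 4-hydroxy-2-methoxy-3,5,6-trimethylbenzoate
Conditions: HCl, MeOH, 45 °C
Reagents that add atoms: none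
Why: Acid-catalysed transacetalisation to methanol (MOM cleavage) should free the C4 phenol while the hindered methyl ester and the aryl methyl ether are inert.

Step 7
Reactants: 15 atraric acid (methyl 2,4-dihydroxy-3,6-dimethylbenzoate)
Product: 16 methyl 5-chloro-2,4-dihydroxy-3,6-dimethylbenzoate
Conditions: SO2Cl2 (1.05 equiv), Et2O, 0 °C to rt
Reagents that add atoms: sulfuryl chloride, O=S(=O)(Cl)Cl
Why: Electrophilic aromatic chlorination can only take place at the single unsubstituted ring carbon, which is ortho to one hydroxyl and para to the other.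

Step 8
Reactants: 16 methyl 5-chloro-2,4-dihydroxy-3,6-dimethylbenzoate
Product: 17 methyl 2,4-bis(benzyloxy)-5-chloro-3,6-dimethylbenzoate
Conditions: BnBr, K2CO3, DMF, 60 °C
Reagents that add atoms: benzyl bromide, BrCc1ccccc1
Why: Williamson ether synthesis on both phenoxides gives acid-stable benzyl ethers that should survive the strongly acidic esterification in step 10, which acetal protection would not.

Step 9
Reactants: 17 methyl 2,4-bis(benzyloxy)-5-chloro-3,6-dimethylbenzoate
Product: 18 2,4-bis(benzyloxy)-5-chloro-3,6-dimethylbenzoic acid
Conditions: KOH, DMSO/H2O, 90 °C; then aq. HCl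
Reagents that add atoms: potassium hydroxide, [K+].[OH-]
Why: Saponification with poorly solvated hydroxide in aqueous DMSO should overcome the di-ortho hindrance of the ester, while the benzyl ethers and the unactivated aryl chloride on a fully substituted ring are stable to base.

Step 10
Reactants: 18 2,4-bis(benzyloxy)-5-chloro-3,6-dimethylbenzoic acid; 14 methyl 4-hydroxy-2-methoxy-3,5,6-trimethylbenzoate
Product: 20 methyl 4-{[2,4-bis(benzyloxy)-5-chloro-3,6-dimethylbenzoyl]oxy}-2-methoxy-3,5,6-trimethylbenzoate, via mixed anhydride 19 (not isolated)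
Conditions: (CF3CO)2O, toluene, rt (18 premixed with the anhydride, then 14)
Reagents that add atoms: none
Why: In this mixed-anhydride esterification the aroyl trifluoroacetate 19 should ionise to a linear acylium ion, stabilised by the ortho and para benzyloxy groups, which is small enough to be captured by the di-ortho-methyl phenol where tetrahedral acyl transfer would stall.

Step 11
Reactants: 20 methyl 4-{[2,4-bis(benzyloxy)-5-chloro-3,6-dimethylbenzoyl]oxy}-2-methoxy-3,5,6-trimethylbenzoate
Product: 22 methyl 4-[(5-chloro-2,4-dihydroxy-3,6-dimethylbenzoyl)oxy]-2-methoxy-3,5,6-trimethylbenzoate, via bis(dichloroboryl) ether 21 (not isolated)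
Conditions: BCl3, C6HMe5, CH2Cl2, −78 °C; then MeOH, aq. work-up
Reagents that add atoms: none
Why: Lewis acid debenzylation with BCl3, with pentamethylbenzene trapping the benzyl cation by Friedel–Crafts alkylation, should cleave both aryl benzyl ethers at −78 °C without touching the aryl methyl ether, either ester or the aryl chloride, which a hydrogenolysis could endanger.

Compound list
1 | 3-chloro-5-methoxyphenol | COc1cc(O)cc(Cl)c1 | starting material
2 | 1-chloro-3-methoxy-5-(methoxymethoxy)benzene | COCOc1cc(Cl)cc(OC)c1 | intermediate
3 | [4-chloro-2-methoxy-6-(methoxymethoxy)phenyl]lithium | [Li]c1c(OC)cc(Cl)cc1OCOC | intermediate (not isolated)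
4 | 5-chloro-1-methoxy-3-(methoxymethoxy)-2-methylbenzene | COCOc1cc(Cl)cc(OC)c1C | intermediate
5 | [6-chloro-4-methoxy-2-(methoxymethoxy)-3-methylphenyl]lithium | COCOc1c([Li])c(Cl)cc(OC)c1C | intermediate (not isolated)
6 | 1-chloro-5-methoxy-3-(methoxymethoxy)-2,4-dimethylbenzene | COc1cc(Cl)c(C)c(OCOC)c1C | intermediate
7 | methyllithium | [Li]C | starting material
8 | carbon dioxide | O=C=O | starting material
9 | [2-chloro-6-methoxy-4-(methoxymethoxy)-3,5-dimethylphenyl]lithium | COc1c([Li])c(Cl)c(C)c(OCOC)c1C | intermediate (not isolated)
10 | 3-methoxy-5-(methoxymethoxy)-4,6-dimethyl-1,2-didehydrobenzene (aryne) | COC1=C(C)C(OCOC)=C(C)C#C1 | intermediate (not isolated)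
11 | [2-methoxy-4-(methoxymethoxy)-3,5,6-trimethylphenyl]lithium | COc1c([Li])c(C)c(C)c(OCOC)c1C | intermediate (not isolated)
12 | 2-methoxy-4-(methoxymethoxy)-3,5,6-trimethylbenzoic acid | COCOc1c(C)c(C)c(C(=O)O)c(OC)c1C | intermediate
13 | methyl 2-methoxy-4-(methoxymethoxy)-3,5,6-trimethylbenzoate | COCOc1c(C)c(C)c(C(=O)OC)c(OC)c1C | intermediate
14 | methyl 4-hydroxy-2-methoxy-3,5,6-trimethylbenzoate | COC(=O)c1c(C)c(C)c(O)c(C)c1OC | intermediate
15 | atraric acid (methyl 2,4-dihydroxy-3,6-dimethylbenzoate) | COC(=O)c1c(C)cc(O)c(C)c1O | starting material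
16 | methyl 5-chloro-2,4-dihydroxy-3,6-dimethylbenzoate | COC(=O)c1c(C)c(Cl)c(O)c(C)c1O | intermediate
17 | methyl 2,4-bis(benzyloxy)-5-chloro-3,6-dimethylbenzoate | COC(=O)c1c(C)c(Cl)c(OCc2ccccc2)c(C)c1OCc1ccccc1 | intermediate
18 | 2,4-bis(benzyloxy)-5-chloro-3,6-dimethylbenzoic acid | OC(=O)c1c(C)c(Cl)c(OCc2ccccc2)c(C)c1OCc1ccccc1 | intermediate
19 | 2,4-bis(benzyloxy)-5-chloro-3,6-dimethylbenzoic trifluoroacetic anhydride | O=C(OC(=O)C(F)(F)F)c1c(C)c(Cl)c(OCc2ccccc2)c(C)c1OCc1ccccc1 | intermediate (not isolated)
20 | methyl 4-{[2,4-bis(benzyloxy)-5-chloro-3,6-dimethylbenzoyl]oxy}-2-methoxy-3,5,6-trimethylbenzoate | COC(=O)c1c(C)c(C)c(OC(=O)c2c(C)c(Cl)c(OCc3ccccc3)c(C)c2OCc2ccccc2)c(C)c1OC | intermediate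
21 | methyl 4-({5-chloro-2,4-bis[(dichloroboranyl)oxy]-3,6-dimethylbenzoyl}oxy)-2-methoxy-3,5,6-trimethylbenzoate | COC(=O)c1c(C)c(C)c(OC(=O)c2c(C)c(Cl)c(OB(Cl)Cl)c(C)c2OB(Cl)Cl)c(C)c1OC | intermediate (not isolated)
22 | methyl 4-[(5-chloro-2,4-dihydroxy-3,6-dimethylbenzoyl)oxy]-2-methoxy-3,5,6-trimethylbenzoate (CNP0231767.0) | COC(=O)c1c(C)c(C)c(OC(=O)c2c(C)c(Cl)c(O)c(C)c2O)c(C)c1OC | target

Total step count: 11. Longest linear sequence: 8 steps (steps 1 to 6, then 10 and 11); the ring B branch (steps 7 to 9) joins at step 10.

Steps most likely to fail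

Step 4 (aryne methylation and carboxylation). The aryne may be consumed by its own precursor 9 or by stray proton sources faster than methyllithium adds. Methyl may also add in part at the carbon beside the methoxy-bearing carbon, or methyllithium may add to the carboxylate during the quench. The fallback sets out from 6 and returns at 13, and avoids the aryne altogether. Aryllithium 9 would be formed as before but carboxylated at −78 °C without warming, so that chlorine is kept, to give 2-chloro-6-methoxy-4-(methoxymethoxy)-3,5-dimethylbenzoic acid F1. MeI and K2CO3 in DMF would convert this into methyl 2-chloro-6-methoxy-4-(methoxymethoxy)-3,5-dimethylbenzoate F2. A Suzuki–Miyaura methylation of the aryl chloride (trimethylboroxine, Pd(OAc)2, SPhos, K3PO4, toluene/H2O, 100 °C) would then deliver 13, and the route continues at step 6.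

Step 3 (second directed lithiation and methylation). Deprotonation may take place in part at the hydrogen between chlorine and methoxy, and the ortho-chloroaryllithium may lose LiCl before it is methylated. The fallback sets out from 4 and returns at 6, bringing in the second methyl through the free phenol, whose only open ortho position is the required one. Acidic methanolysis of 4 (HCl, MeOH) would give 5-chloro-3-methoxy-2-methylphenol F3. Magnesium-mediated ortho-formylation (MgCl2, Et3N, paraformaldehyde, MeCN, reflux) would give 2-chloro-6-hydroxy-4-methoxy-5-methylbenzaldehyde F4. Ionic hydrogenation (Et3SiH, CF3CO2H) would reduce the formyl group to methyl and give 3-chloro-5-methoxy-2,6-dimethylphenol F5, and MOMCl with iPr2NEt would return 6.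

Step 10 (depside esterification). Acyl transfer between two di-ortho-substituted partners may stall, with trifluoroacetylation of the phenol or acid-induced loss of a benzyl group competing. The fallback sets out from 18 and 14 and returns at 20, moving the acyl transfer to basic conditions with a preformed nucleophile. Oxalyl chloride with catalytic DMF in CH2Cl2 would convert 18 into 2,4-bis(benzyloxy)-5-chloro-3,6-dimethylbenzoyl chloride F6. Phenol 14 and NaH in THF would give sodium 3-methoxy-4-(methoxycarbonyl)-2,5,6-trimethylphenolate F7. The two would be combined in THF and heated to give 20 by addition–elimination.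

Further compounds
F1 | step 4 | 2-chloro-6-methoxy-4-(methoxymethoxy)-3,5-dimethylbenzoic acid | COCOc1c(C)c(Cl)c(C(=O)O)c(OC)c1C
F2 | step 4 | methyl 2-chloro-6-methoxy-4-(methoxymethoxy)-3,5-dimethylbenzoate | COCOc1c(C)c(Cl)c(C(=O)OC)c(OC)c1C
F3 | step 3 | 5-chloro-3-methoxy-2-methylphenol | COc1cc(Cl)cc(O)c1C
F4 | step 3 | 2-chloro-6-hydroxy-4-methoxy-5-methylbenzaldehyde | COc1cc(Cl)c(C=O)c(O)c1C
F5 | step 3 | 3-chloro-5-methoxy-2,6-dimethylphenol | COc1cc(Cl)c(C)c(O)c1C
F6 | step 10 | 2,4-bis(benzyloxy)-5-chloro-3,6-dimethylbenzoyl chloride | O=C(Cl)c1c(C)c(Cl)c(OCc2ccccc2)c(C)c1OCc1ccccc1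
F7 | step 10 | sodium 3-methoxy-4-(methoxycarbonyl)-2,5,6-trimethylphenolate | COC(=O)c1c(C)c(C)c([O-])c(C)c1OC.[Na+]
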